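The ash flask held 5.7 mM of impurity against 5.00 mM of free catalyst, the loading being counted on the left-handed substrate, and I began from that surplus.

| setting | ash | cedar | flask |
|---|---|---|---|
| left-handed substrate | 0.050 M | 0.050 M | 0.050 M |
| right-handed substrate | 0.050 M | 0.050 M | 0.050 M |
| reagent | 3 equiv | 3 equiv | 3.00 equiv |
| free catalyst | 10 mol% | 10 mol% | 10 mol% |
| added ligand | 21 mM | 32 mM | 21 mM |
| impurity | 5.7 mM | 5.7 mM | 5.7 mM |
| remark | the very flask that is asked about, followed so far | run made earlier |  |
| time |  |  | 8.0 d |

| run | time / d | left-handed product / % |
|---|---|---|
| ash | 0.250 | 15.2 |
| ash | 0.833 | 17.9 |
| ash | 1.25 | 18.2 |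
| ash | 2.08 | 17.6 |
| ash | 3.00 | 18.3 |
| ash | 4.00 | 18.6 |
| ash | 5.00 | 18.5 |
| cedar | 0.500 | 16.5 |
| cedar | 0.833 | 17.6 |
| cedar | 1.04 | 17.7 |
| cedar | 1.67 | 17.9 |
| cedar | 2.50 | 18.0 |
| cedar | 4.00 | 17.5 |
| cedar | 6.00 | 18.3 |

(readings scatter by 0.3 percentage points)

- free catalyst is single-handed; left-handed substrate and right-handed substrate are mirror images of each other, charged as a racemate, each of them at the stated concentration
- left-handed product taken out counts as made
- the earlier runs were read with a standard deviation of 0.3 percentage points
- reactions considered so far: reagent + free catalyst + left-handed substrate -> free catalyst + left-handed product; free catalyst + impurity -> spent catalyst; free catalyst + added ligand <-> idle complex; reagent + free catalyst + right-handed substrate -> free catalyst + right-handed product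
- additions bring no volume worth counting

- east: at 8.0 d add free catalyst, 50.0% of the amount charged, then wait 8.0 d
- north: at 8.0 d take out 90% of the left-handed product then present, then wait 8.0 d
- west: change nothing and wait 8.0 d more
- south-west: at 8.0 d add reagent, 50.0% of the amount charged, then wait 8.0 d

- left-handed product, in percent of the left-handed substrate and right-handed substrate together first charged, at 8.0 d
- what to do for the largest gain in left-handed product; "none" if nothing gains more than 2 percentage points (east / north / west / south-west / none)
- left-handed product present, with what was taken out counted in, in percent of the left-handed substrate and right-handed substrate together first charged, after north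
- left-handed product present, with what was taken out counted in, in percent of the left-handed substrate and right-handed substrate together first charged, after south-west

I read the runs as a ladder of clocks. The fastest rung was the rise. Taking the ash level of 18.2% as a reading, the first point of ash gave a time constant near 0.140 d, and cedar, with more added ligand, gave 0.213 d. On the next rung nothing climbed: cedar ended at 18.3% and ash at 18.5%, so the ligand had stretched the clock and left the ceiling.

The slowest rung was the supply. Reagent, at 150 mM, exceeded both substrates together, 100 mM, and 63.5% of the left-handed substrate still stood at the ash level. I therefore took the catalyst as the limiting reagent of its own poisoning, with 12.3% of the impurity outlasting it.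

With the reagent level taken as held, substrate and impurity each fall in proportion to themselves and to the same free catalyst, which cancels in their ratio, parked or not. I defined the reach as the logarithm of the fraction of left-handed substrate left over the logarithm of the fraction of impurity left, and from ash it was 0.216.

So I expected the level to hold at 8.0 d, with north and south-west gaining nothing. East adds 2.50 mM of catalyst, more than the 0.700 mM of surplus impurity, so I expected the left-handed product to run on toward 50.0%.

The forecast gave 18.2%, chose north, and put g2 at 28.6% and g4 at 20%, reading the stall thus: “it looks like an equilibrium or product-limited ceiling”.

The flask gave 18.0%, and the best choice was east, gaining 32 percentage points; g2 and g4 both stayed at 18.0%.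

    reagent + free catalyst + left-handed substrate → free catalyst + left-handed product (k = 0.390 M⁻² s⁻¹)
    free catalyst + impurity → spent catalyst (k = 0.250 M⁻¹ s⁻¹)
    free catalyst + added ligand ⇌ idle complex, settled at all times (K = 150 M⁻¹)
    reagent + free catalyst + right-handed substrate → free catalyst + right-handed product (k = 0.140 M⁻² s⁻¹)

Taking away the passing of free catalyst and impurity into spent catalyst lifted the simulated run from 18.0% to 50.0%, the largest single effect, and it cut the gain from east to 0 points. For the neighbour with 0.023 M of impurity, the surplus gave 78.3% of impurity left, against 78% simulated, and the reach gave 2.58% of left-handed product, against 2.75% simulated.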